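**Plan**

1. Retrosynthetic cuts: the C6–O ester bond; the C9–C11 and C9–OH bonds (formyl carbon and hydroxyl both delivered to a C9 ketone); then both ring A bonds, C10–C1 and C4–C5, in one [4+2] disconnection to 2,6-dimethyl-1,4-benzoquinone and 4-methylpenta-1,3-diene.
2. Enabling feature: ring B carries its functionalised carbons C6 and C9 in a 1,4 relationship and has two methyl-bearing edges, C7=C8 and C5–C10, which is the pattern of the quinone. Ring A (C1–C5, C10) is all carbon, and C1–C4 with the gem-dimethyl C4 is a 1,1-dimethylbutadiene that adds across C5=C10.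
3. Forward: ring B is bought as the quinone and ring A is closed onto it last, in step 1. The ring A olefin is then hydrogenated, and the C6 carbonyl that activated the cycloaddition is removed through its enol triflate to give a 5,7-dien-9-one.
4. Hydroboration returns oxygen to C6. The C9 ketone is then homologated (epoxide, hydride shift) to the 11-aldehyde and hydroxylated at C9, and the C6 alcohol is acylated with octatrienoic acid made from sorbaldehyde.
5. Stereochemistry: C10 from the chiral oxazaborolidinium catalyst; C5 and C6 together from syn hydroboration on the α face, away from the axial C4 and C10 methyls; C9 from α-face enolate hydroxylation; the E olefins from sorbaldehyde and the Doebner condensation.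

Key step: step 1

Remark: locants follow drimane numbering (ring A = C1–C5 and C10, ring B = C5–C10, C11 = formyl carbon); α is the face opposite the C10 methyl group.

Assumption: the facial sense of step 1 is taken from the accepted pre-transition-state model for oxazaborolidinium-bound quinones, which calls for the catalyst made from (R)-α,α-diphenylprolinol; it was derived from the model and not checked against a reported example.

**Step 1**
Reactants: 1 2,6-dimethyl-1,4-benzoquinone; 2 4-methylpenta-1,3-diene
Product: 3 (4aR,8aS)-2,5,5,8a-tetramethyl-4a,5,8,8a-tetrahydronaphthalene-1,4-dione (cis-fused cycloadduct)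
Conditions: (3aR)-1-(2-methylphenyl)-3,3-diphenyltetrahydro-1H,3H-pyrrolo[1,2-c][1,3,2]oxazaborole (20 mol %), (CF3SO2)2NH (20 mol %), 2 (4 equiv), CH2Cl2, −78 to −40 °C
Reagents that add atoms: none
Why: The protonated oxazaborolidine binds the quinone at the C6 carbonyl, the only one flanked by two C–H groups, so the methyl-bearing C10 becomes the β-carbon of the activated enone; the [4+2] cycloaddition is concerted but highly asynchronous, the unsubstituted CH2 terminus of the diene bonding first to C10 while positive charge builds on the dimethyl-substituted terminus, which then closes on C5. The closest known reaction type is the oxazaborolidinium-catalysed enantioselective Diels–Alder reaction of 1,4-benzoquinones with 1,3-dienes. Ring A is closed in the [4+2] mode through the C10–C1 and C5–C4 bonds, suprafacially on the quinone olefin, which gives the cis ring fusion. C10 is set by the catalyst, whose phenyl group lies under the reacting C5=C10 bond and leaves one face open to the diene; C5 forms cis to the C10 methyl and is re-set in step 5. The step needs regiocontrol (gem-dimethyl terminus to C5), secured by the binding site of the catalyst and reinforced because the opposite orientation would create vicinal quaternary carbons; site control is no issue because the two quinone olefins are equivalent by symmetry. The C6 carbonyl is the activating group and is taken out again in steps 3 and 4.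

**Step 2**
Reactants: 3 cis-fused cycloadduct
Product: 4 (4aR,8aS)-2,5,5,8a-tetramethyl-4a,5,6,7,8,8a-hexahydronaphthalene-1,4-dione
Conditions: H2 (1 atm), RhCl(PPh3)3 (5 mol %), toluene–EtOH, rt
Reagents that add atoms: none
Why: Homogeneous hydrogenation with RhCl(PPh3)3 saturates the isolated cis-disubstituted ring A olefin left by the cycloaddition and spares the trisubstituted, electron-poor enedione olefin, the usual chemoselectivity of this catalyst, and no stereocentre is formed.

**Step 3**
Reactants: 4 cis-fused enedione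
Product: 6 (4aS)-3,4a,8,8-tetramethyl-4-oxo-4,4a,5,6,7,8-hexahydronaphthalen-1-yl trifluoromethanesulfonate, via potassium C6 enolate 5 (not isolated)
Conditions: KN(SiMe3)2, THF, −78 °C; then PhN(SO2CF3)2, −78 to 0 °C
Reagents that add atoms: N-phenylbis(trifluoromethanesulfonimide), O=S(=O)(N(c1ccccc1)S(=O)(=O)C(F)(F)F)C(F)(F)F
Why: Kinetic enolisation and O-sulfonylation (enol triflate formation) touch only the C6 carbonyl, because C5–H is the only α-hydrogen of either carbonyl (C9 is flanked by the quaternary C10 and the vinylic C8), and the cis C5 stereocentre is erased.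

**Step 4**
Reactants: 6 dienyl triflate
Product: 7 (8aS)-2,5,5,8a-tetramethyl-6,7,8,8a-tetrahydronaphthalen-1(5H)-one (5,7-dien-9-one)
Conditions: Pd(OAc)2 (5 mol %), PPh3 (10 mol %), HCO2H, Et3N, DMF, 60 °C
Reagents that add atoms: none
Why: Palladium-catalysed formate reduction of an enol triflate (oxidative addition of zerovalent palladium, formate exchange, loss of CO2, C–H reductive elimination) removes the C6 oxygen and leaves the 5,7-dien-9-one whose C5=C6 olefin is the handle for step 5, and no stereocentre is formed.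

**Step 5**
Reactants: 7 5,7-dien-9-one
Product: 9 (4S,4aS,8aS)-2,5,5,8a-tetramethyl-1,4,4a,5,6,7,8,8a-octahydronaphthalene-1,4-diol (drim-7-ene-type 6α,9-diol, C9 epimers), via organoborane adduct 8 (not isolated)
Conditions: BH3·THF, THF, 0 °C to rt; then NaOH, H2O2, H2O, 0 °C
Reagents that add atoms: hydrogen peroxide, OO
Why: Hydroboration–oxidation of a conjugated diene, as in the conversion of steroidal 5,7-dienes into 5α-7-en-6α-ols: BH3 first reduces the hindered C9 carbonyl (either epimer, erased in step 7), the resulting allylic borate and the fully substituted C8 deactivate C7=C8, and syn addition across C5=C6 puts boron on C6 and hydrogen on C5 from the α face, away from the axial methyl groups on C4 and C10, so that oxidation with retention gives the trans ring fusion (5α-H) and the 6α-hydroxyl in one operation.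

**Step 6**
Reactants: 9 6α,9-diol
Product: 10 (4S,4aS,8aS)-4-[(tert-butyldimethylsilyl)oxy]-2,5,5,8a-tetramethyl-1,4,4a,5,6,7,8,8a-octahydronaphthalen-1-ol (C9 epimers)
Conditions: TBSCl (1.1 equiv), imidazole, DMF, 0 °C
Reagents that add atoms: tert-butyldimethylsilyl chloride, CC(C)(C)[Si](C)(C)Cl
Why: Silyl ether formation under steric control should take the C6 hydroxyl, flanked by a tertiary CH and a vinylic CH, ahead of the C9 hydroxyl, which is neopentylic (quaternary C10) and flanked by the methyl-bearing C8, and no stereocentre is formed.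

**Step 7**
Reactants: 10 C6 silyl ether
Product: 11 (4S,4aS,8aS)-4-[(tert-butyldimethylsilyl)oxy]-2,5,5,8a-tetramethyl-4a,5,6,7,8,8a-hexahydronaphthalen-1(4H)-one
Conditions: Dess–Martin periodinane, NaHCO3, CH2Cl2, rt
Reagents that add atoms: none
Why: Dess–Martin oxidation of the remaining allylic alcohol converges both C9 epimers on the enone and restores the C9 carbonyl for one-carbon homologation, while C5 is no longer next to a carbonyl and cannot epimerise.

**Step 8**
Reactants: 11 6α-silyloxy enone
Product: 12 spiro-epoxide of 11 at C9 (9,11-epoxide, CH2 on the α face, oxygen on the β face)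
Conditions: Me3S+ I−, n-butyllithium, THF, −10 to 0 °C; then 11, 0 °C to rt
Reagents that add atoms: trimethylsulfonium iodide, C[S+](C)C.[I-]
Why: Corey–Chaykovsky epoxidation with the unstabilised sulfonium ylide proceeds by 1,2-addition to the enone carbonyl, the ylide being small enough for the neopentylic C9 and approaching from the α face opposite the axial C10 methyl, which sets a C9 configuration that is erased in step 10.

**Step 9**
Reactants: 12 vinyl epoxide
Product: 13 (1S,4S,4aS,8aS)-4-[(tert-butyldimethylsilyl)oxy]-2,5,5,8a-tetramethyl-1,4,4a,5,6,7,8,8a-octahydronaphthalene-1-carbaldehyde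
Conditions: MgBr2·OEt2, Et2O–CH2Cl2, 0 °C
Reagents that add atoms: none
Why: Meinwald rearrangement of a vinyl oxirane, in which the Lewis acid opens the allylic C9–O bond and a 1,2-hydride shift from C11 to C9 gives the β,γ-unsaturated aldehyde without moving the C7=C8 olefin; the hydride arrives anti to the leaving oxygen and places the formyl group equatorial (β), although the C9 configuration is immaterial.

**Step 10**
Reactants: 13 β,γ-unsaturated aldehyde
Product: 15 (1R,4S,4aS,8aS)-4-[(tert-butyldimethylsilyl)oxy]-1-hydroxy-2,5,5,8a-tetramethyl-1,4,4a,5,6,7,8,8a-octahydronaphthalene-1-carbaldehyde, via potassium dienolate 14 (not isolated)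
Conditions: KN(SiMe3)2, THF, −78 °C; then 2-(phenylsulfonyl)-3-phenyloxaziridine, −78 °C; NH4Cl (aq)
Reagents that add atoms: 2-(phenylsulfonyl)-3-phenyloxaziridine, O=S(=O)(c1ccccc1)N1OC1c1ccccc1
Why: α-Hydroxylation of an aldehyde enolate with an N-sulfonyloxaziridine: the potassium dienolate reacts at its α-carbon C9 from the α face, opposite the axial C10 methyl of the trans-decalin, which gives the 9α-hydroxy-9β-formyl arrangement (9R) as in the C9 hydroxylation of related drim-7-en-11-als, and the equatorial 6α-silyloxy group is not aligned for elimination from the dienolate at −78 °C.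

**Step 11**
Reactants: 15 silyl-protected hydroxy aldehyde
Product: 16 (1R,4S,4aS,8aS)-1,4-dihydroxy-2,5,5,8a-tetramethyl-1,4,4a,5,6,7,8,8a-octahydronaphthalene-1-carbaldehyde (6α,9α-dihydroxydrim-7-en-11-al)
Conditions: HF·pyridine, pyridine, THF, 0 °C to rt
Reagents that add atoms: none
Why: Fluoride-mediated desilylation under buffered, non-basic conditions frees the C6 hydroxyl without touching the tertiary α-hydroxy aldehyde, and no stereocentre is affected.

**Step 12**
Reactants: 17 (2E,4E)-hexa-2,4-dienal; 18 malonic acid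
Product: 20 (2E,4E,6E)-octa-2,4,6-trienoic acid, via hexadienylidenemalonic acid 19 (not isolated)
Conditions: pyridine, piperidine (cat.), 90 °C; HCl (aq) work-up
Reagents that add atoms: none
Why: Knoevenagel condensation in the Doebner modification, in which decarboxylation of the alkylidenemalonic acid in pyridine gives the thermodynamically favoured E olefin while the two existing E olefins are retained.

**Step 13**
Reactants: 16 6α,9α-dihydroxydrim-7-en-11-al; 20 (2E,4E,6E)-octa-2,4,6-trienoic acid
Product: 22 target CNP0223516.2, via mixed anhydride 21 (not isolated)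
Conditions: 20, 2,4,6-trichlorobenzoyl chloride, Et3N, toluene, rt; then 16, DMAP, rt
Reagents that add atoms: none
Why: Yamaguchi esterification, in which the mixed anhydride acylates under DMAP catalysis only the secondary 6α-hydroxyl, the tertiary C9 hydroxyl being inert, and the C6 configuration is retained because the C6–O bond is not broken.

**Compound list**

1 | 2,6-dimethyl-1,4-benzoquinone | CC1=CC(=O)C=C(C)C1=O | starting material
2 | 4-methylpenta-1,3-diene | C=CC=C(C)C | starting material
3 | (4aR,8aS)-2,5,5,8a-tetramethyl-4a,5,8,8a-tetrahydronaphthalene-1,4-dione | O=C1C=C(C)C(=O)[C@@]2(C)CC=CC(C)(C)[C@@H]12 | intermediate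
4 | (4aR,8aS)-2,5,5,8a-tetramethyl-4a,5,6,7,8,8a-hexahydronaphthalene-1,4-dione | O=C1C=C(C)C(=O)[C@@]2(C)CCCC(C)(C)[C@@H]12 | intermediate
5 | potassium (4aS)-3,4a,8,8-tetramethyl-4-oxo-4,4a,5,6,7,8-hexahydronaphthalen-1-olate | CC1=CC([O-])=C2C(C)(C)CCC[C@]2(C)C1=O.[K+] | intermediate
6 | (4aS)-3,4a,8,8-tetramethyl-4-oxo-4,4a,5,6,7,8-hexahydronaphthalen-1-yl trifluoromethanesulfonate | CC1=CC(OS(=O)(=O)C(F)(F)F)=C2C(C)(C)CCC[C@]2(C)C1=O | intermediate
7 | (8aS)-2,5,5,8a-tetramethyl-6,7,8,8a-tetrahydronaphthalen-1(5H)-one | CC1=CC=C2C(C)(C)CCC[C@]2(C)C1=O | intermediate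
8 | 6α-boryl 9-boryloxy adduct of 7 (drawn as the BH2 species; 5α-H, C9 epimers) | B[C@H]1C=C(C)C(OB)[C@@]2(C)CCCC(C)(C)[C@H]12 | intermediate
9 | (4S,4aS,8aS)-2,5,5,8a-tetramethyl-1,4,4a,5,6,7,8,8a-octahydronaphthalene-1,4-diol (C1 epimers) | O[C@H]1C=C(C)C(O)[C@@]2(C)CCCC(C)(C)[C@H]12 | intermediate
10 | (4S,4aS,8aS)-4-[(tert-butyldimethylsilyl)oxy]-2,5,5,8a-tetramethyl-1,4,4a,5,6,7,8,8a-octahydronaphthalen-1-ol (C1 epimers) | CC(C)(C)[Si](C)(C)O[C@H]1C=C(C)C(O)[C@@]2(C)CCCC(C)(C)[C@H]12 | intermediate
11 | (4S,4aS,8aS)-4-[(tert-butyldimethylsilyl)oxy]-2,5,5,8a-tetramethyl-4a,5,6,7,8,8a-hexahydronaphthalen-1(4H)-one | CC(C)(C)[Si](C)(C)O[C@H]1C=C(C)C(=O)[C@@]2(C)CCCC(C)(C)[C@H]12 | intermediate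
12 | (4S,4aS,8aS)-4-[(tert-butyldimethylsilyl)oxy]-2,5,5,8a-tetramethyl-4a,5,6,7,8,8a-hexahydro-4H-spiro[naphthalene-1,2'-oxirane], epoxide oxygen syn to the 8a-methyl | CC(C)(C)[Si](C)(C)O[C@H]1C=C(C)[C@@]3(CO3)[C@@]2(C)CCCC(C)(C)[C@H]12 | intermediate
13 | (1S,4S,4aS,8aS)-4-[(tert-butyldimethylsilyl)oxy]-2,5,5,8a-tetramethyl-1,4,4a,5,6,7,8,8a-octahydronaphthalene-1-carbaldehyde | CC(C)(C)[Si](C)(C)O[C@H]1C=C(C)[C@H](C=O)[C@@]2(C)CCCC(C)(C)[C@H]12 | intermediate
14 | potassium dienolate of 13 (C11 enolate, C9=C11 and C7=C8) | [K+].[O-]C=C1C(C)=C[C@H](O[Si](C)(C)C(C)(C)C)[C@H]2C(C)(C)CCC[C@]12C | intermediate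
15 | (1R,4S,4aS,8aS)-4-[(tert-butyldimethylsilyl)oxy]-1-hydroxy-2,5,5,8a-tetramethyl-1,4,4a,5,6,7,8,8a-octahydronaphthalene-1-carbaldehyde | CC(C)(C)[Si](C)(C)O[C@H]1C=C(C)[C@](O)(C=O)[C@@]2(C)CCCC(C)(C)[C@H]12 | intermediate
16 | (1R,4S,4aS,8aS)-1,4-dihydroxy-2,5,5,8a-tetramethyl-1,4,4a,5,6,7,8,8a-octahydronaphthalene-1-carbaldehyde | O[C@H]1C=C(C)[C@](O)(C=O)[C@@]2(C)CCCC(C)(C)[C@H]12 | intermediate
17 | (2E,4E)-hexa-2,4-dienal | C/C=C/C=C/C=O | starting material
18 | malonic acid | OC(=O)CC(=O)O | starting material
19 | 2-[(2E,4E)-hexa-2,4-dien-1-ylidene]propanedioic acid | C/C=C/C=C/C=C(C(=O)O)C(=O)O | intermediate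
20 | (2E,4E,6E)-octa-2,4,6-trienoic acid | C/C=C/C=C/C=C/C(=O)O | intermediate
21 | (2E,4E,6E)-octa-2,4,6-trienoic 2,4,6-trichlorobenzoic anhydride | C/C=C/C=C/C=C/C(=O)OC(=O)c1c(Cl)cc(Cl)cc1Cl | intermediate
22 | (1S,4R,4aS,8aS)-4-formyl-4-hydroxy-3,4a,8,8-tetramethyl-1,4,4a,5,6,7,8,8a-octahydronaphthalen-1-yl (2E,4E,6E)-octa-2,4,6-trienoate (drimane numbering 5S,6S,9R,10S; 6α-acyloxy, 9α-hydroxy) | C/C=C/C=C/C=C/C(=O)O[C@H]1C=C(C)[C@](O)(C=O)[C@@]2(C)CCCC(C)(C)[C@H]12 | target

Total step count: 13. Longest linear sequence: 12 steps (steps 1 to 11 and 13).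

**Steps most likely to fail**

Step 1. The diene is hindered at its dimethyl terminus and prone to acid-induced oligomerisation, so the cycloaddition may be too slow at the temperature that keeps regio- and enantiocontrol. The fallback sets out from 1 and uses a more nucleophilic diene whose extra oxygen is removed afterwards. Kinetic enol silylation of 4-methylpent-3-en-2-one (LiN(i-Pr)2, TBSCl) gives 2-(tert-butyldimethylsilyloxy)-4-methylpenta-1,3-diene F1. Under the same catalyst F1 should add to 1 with the same regiochemistry to give the C2 silyl enol ether cycloadduct F2. CsF and PhN(SO2CF3)2 in DME convert it into the ring A enol triflate F3, and Pd(OAc)2/PPh3/HCO2H/Et3N reduction returns to the route at 3.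

Step 5. Hydroboration may compete at the C7=C8 olefin or on the β face, and the allylic borane may be lost by protodeboronation before oxidation. The fallback sets out from 4 and sets C5 and C6 separately. Deprotonation at C5 with LiN(SiMe3)2 and protonation of the enolate on the α face (the axial C4 and C10 methyls cover the β face) should give the trans-fused enedione F4. NaBH4/CeCl3·7H2O reduces the less hindered C6 carbonyl from the α face to the 6β-hydroxy enone F5. Mesylation gives the mesylate F6, and displacement with CsOAc and 18-crown-6 in toluene at this allylic carbon inverts C6 to the 6α-acetate F7. K2CO3 in MeOH gives the 6α-hydroxy enone F8, and TBSCl/imidazole returns to the route at 11.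

Step 3. Deprotonation at the C8 methyl group (vinylogous) may compete with removal of the hindered ring-fusion hydrogen and lead to the isomeric triflate. The fallback sets out from 4 and avoids enolisation. NaBH4/CeCl3·7H2O reduces the C6 carbonyl (the C9 carbonyl is neopentylic) to the cis-fused hydroxy enone F9. Its mesylate F10 eliminates with DBU towards C5, the only β-hydrogen, and returns to the route at 7.

**Further compounds**

F1 | step 1 | 2-(tert-butyldimethylsilyloxy)-4-methylpenta-1,3-diene | C=C(O[Si](C)(C)C(C)(C)C)C=C(C)C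
F2 | step 1 | (4aR,8aS)-7-(tert-butyldimethylsilyloxy)-2,5,5,8a-tetramethyl-4a,5,8,8a-tetrahydronaphthalene-1,4-dione | O=C1C=C(C)C(=O)[C@@]2(C)CC(O[Si](C)(C)C(C)(C)C)=CC(C)(C)[C@@H]12
F3 | step 1 | ring A enol triflate of the cis-fused enedione (cycloadduct 3 bearing OSO2CF3 on C2, drimane numbering) | O=C1C=C(C)C(=O)[C@@]2(C)CC(OS(=O)(=O)C(F)(F)F)=CC(C)(C)[C@@H]12
F4 | step 5 | (4aS,8aS)-2,5,5,8a-tetramethyl-4a,5,6,7,8,8a-hexahydronaphthalene-1,4-dione (trans-fused) | O=C1C=C(C)C(=O)[C@@]2(C)CCCC(C)(C)[C@H]12
F5 | step 5 | (4R,4aS,8aS)-4-hydroxy-2,5,5,8a-tetramethyl-4a,5,6,7,8,8a-hexahydronaphthalen-1(4H)-one (6β-alcohol) | O[C@@H]1C=C(C)C(=O)[C@@]2(C)CCCC(C)(C)[C@H]12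
F6 | step 5 | methanesulfonate of F5 | CS(=O)(=O)O[C@@H]1C=C(C)C(=O)[C@@]2(C)CCCC(C)(C)[C@H]12
F7 | step 5 | (1S,4aS,8aS)-3,4a,8,8-tetramethyl-4-oxo-1,4,4a,5,6,7,8,8a-octahydronaphthalen-1-yl acetate (6α-acetate) | CC(=O)O[C@H]1C=C(C)C(=O)[C@@]2(C)CCCC(C)(C)[C@H]12
F8 | step 5 | (4S,4aS,8aS)-4-hydroxy-2,5,5,8a-tetramethyl-4a,5,6,7,8,8a-hexahydronaphthalen-1(4H)-one (6α-alcohol) | O[C@H]1C=C(C)C(=O)[C@@]2(C)CCCC(C)(C)[C@H]12
F9 | step 3 | (4aR,8aS)-4-hydroxy-2,5,5,8a-tetramethyl-4a,5,6,7,8,8a-hexahydronaphthalen-1(4H)-one (cis-fused, C4 epimers) | OC1C=C(C)C(=O)[C@@]2(C)CCCC(C)(C)[C@@H]12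
F10 | step 3 | methanesulfonate of F9 | CS(=O)(=O)OC1C=C(C)C(=O)[C@@]2(C)CCCC(C)(C)[C@@H]12
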